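**Retrosynthetic overview**

1. Feature: the benzylic methine on C8 of ring A lies next to the C8a oxygen (O1) and is 1,3-related to the ketone of the heptanone arm, so the methine, the arm CH2, the ketone carbon and O1 map onto C4, C3, C2 and O1 of a 2-methoxychroman ketal.
2. Last disconnection: flavonol ring C comes from a Baker–Venkataraman shift and cyclodehydration of a ring A 2-hydroxy-ω-benzyloxyacetophenone, after which four benzyl ethers are removed by hydrogenolysis.
3. The acyl group is placed ortho to the phenol that the ketal releases; the ketone released with it is held as a dioxolane through the basic steps.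
4. Key disconnection: the chroman ketal comes from a chiral phosphoric acid-catalysed [4+2] of the ortho-quinone methide of racemic benzylic alcohol 7 with enol ether 9 (methine–CH2 bond, O1–ketal carbon bond, (R)-methine).
5. Alcohol 7 comes from an arylethyl Grignard reagent and 4,6-bis(benzyloxy)-2-hydroxybenzaldehyde, and 9 from methylenation of methyl 3-phenylpropanoate; ring order is temporary pyran ring (step 6), opened (step 7), then flavone ring C (step 11).

Key step: step 6

TRIP, 3,3'-bis(2,4,6-triisopropylphenyl)-1,1'-binaphthyl-2,2'-diyl hydrogen phosphate, is used as the enantiomer that delivers the (4R) adduct.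

**Route**

Step 1
Reactants: 1 2,4,6-trihydroxybenzaldehyde
Product: 2 4,6-bis(benzyloxy)-2-hydroxybenzaldehyde
Conditions: BnBr (2.05 equiv), K2CO3 (2.2 equiv), DMF, 0 °C → rt
Reagents that add atoms: benzyl bromide BrCc1ccccc1
Why: Williamson etherification should take the para hydroxyl and one ortho hydroxyl, while the last hydroxyl is held in a hydrogen bond to the aldehyde and stays free.

Step 2
Reactants: 3 2-(4-hydroxy-3-methoxyphenyl)ethanol
Product: 4 2-[4-(benzyloxy)-3-methoxyphenyl]ethanol
Conditions: BnBr (1.1 equiv), K2CO3, acetone, reflux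
Reagents that add atoms: benzyl bromide BrCc1ccccc1
Why: Williamson etherification, in which K2CO3 deprotonates only the phenol, so the primary alcohol should stay free.

Step 3
Reactants: 4 2-[4-(benzyloxy)-3-methoxyphenyl]ethanol
Product: 5 1-(benzyloxy)-4-(2-bromoethyl)-2-methoxybenzene
Conditions: CBr4, PPh3, CH2Cl2, 0 °C
Reagents that add atoms: carbon tetrabromide BrC(Br)(Br)Br
Why: Appel reaction on a primary alcohol (bromide displaces the alkoxyphosphonium group), with the benzyl and methyl ethers inert.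

Step 4
Reactants: 5 1-(benzyloxy)-4-(2-bromoethyl)-2-methoxybenzene; 2 4,6-bis(benzyloxy)-2-hydroxybenzaldehyde
Product: 7 racemic 3,5-bis(benzyloxy)-2-{3-[4-(benzyloxy)-3-methoxyphenyl]-1-hydroxypropyl}phenol, via arylethylmagnesium bromide 6 (not isolated)
Conditions: 5 (2.2 equiv), Mg, I2 (cat.), THF, 40 °C; then 2 (1 equiv), 0 °C → rt; aq. NH4Cl; Et3N-deactivated silica
Reagents that add atoms: none
Why: Grignard 1,2-addition, in which the first equivalent forms the magnesium phenoxide that chelates and activates the aldehyde; the new carbinol centre needs no control because step 6 erases it.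

Step 5
Reactants: 8 methyl 3-phenylpropanoate
Product: 9 2-methoxy-4-phenylbut-1-ene
Conditions: Cp2TiMe2 (2.2 equiv), toluene, 65 °C, dark; pentane, filtration through basic Al2O3
Reagents that add atoms: dimethyltitanocene [CH3-].[CH3-].[Ti+4].c1cc[cH-]c1.c1cc[cH-]c1
Why: Petasis methylenation of the ester carbonyl should give the 1,1-disubstituted enol ether as a single regioisomer, which an elimination from the dimethyl ketal of 4-phenylbutan-2-one would not guarantee.

Step 6
Reactants: 7 racemic 3,5-bis(benzyloxy)-2-{3-[4-(benzyloxy)-3-methoxyphenyl]-1-hydroxypropyl}phenol; 9 2-methoxy-4-phenylbut-1-ene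
Product: 11 (4R)-5,7-bis(benzyloxy)-4-{2-[4-(benzyloxy)-3-methoxyphenyl]ethyl}-2-methoxy-2-(2-phenylethyl)chroman (both C2 epimers), via ortho-quinone methide 10 (not isolated)
Conditions: TRIP (10 mol %, using the enantiomer that gives the 4R chroman), 9 (3 equiv), 4 Å MS, toluene, 0 °C
Reagents that add atoms: none
Why: The acid protonates the benzylic hydroxyl of 7, water leaves with help from the ortho and para oxygen substituents, and ortho-quinone methide 10 stays hydrogen-bonded to the chiral phosphate while the terminal CH2 of 9 adds to the methide carbon and the phenolic oxygen captures the oxocarbenium carbon. The closest known reaction type is the chiral phosphoric acid-catalysed inverse-demand oxa-Diels–Alder reaction of ortho-quinone methides generated in situ with electron-rich alkenes. The pyran ring closes in a concerted but asynchronous [4+2] mode with the C–C bond leading (a 6-exo-trig capture of the oxocarbenium ion by oxygen if the process turns stepwise). C4 is controlled by the phosphate, which shields one face of the planar methide carbon, and both enantiomers of 7 converge because their carbinol centre is lost in 10; the ketal carbon C2 forms without control and is destroyed in step 7. The step needs face selectivity and trapping by 9 ahead of tautomerisation to the 2-vinylphenol, dimerisation or Friedel–Crafts attack by the guaiacyl ring. The two benzyloxy groups make ionisation easy and make 10 too unreactive to add 9 without the acid, so bond formation should run through the catalyst-bound species, while the excess of the far more nucleophilic enol ether and the sieves (which keep water from hydrolysing 9) secure the chemoselectivity.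

Step 7
Reactants: 11 (4R)-5,7-bis(benzyloxy)-4-{2-[4-(benzyloxy)-3-methoxyphenyl]ethyl}-2-methoxy-2-(2-phenylethyl)chroman
Product: 12 3,5-bis(benzyloxy)-2-{(2R)-4-[4-(benzyloxy)-3-methoxyphenyl]-1-[2-(2-phenylethyl)-1,3-dioxolan-2-yl]butan-2-yl}phenol
Conditions: HOCH2CH2OH (10 equiv), PPTS (10 mol %), benzene, reflux, Dean–Stark
Reagents that add atoms: ethylene glycol OCCO
Why: Acid-catalysed transketalisation, in which the aryl alkyl ketal ionises readily, glycol traps the oxocarbenium ion, and the dialkyl dioxolane with a free phenol should be the favoured isomer because an aryloxy ketal is the weaker one; removal of methanol drives the exchange and the remote (R)-methine is not touched.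

Step 8
Reactants: 12 3,5-bis(benzyloxy)-2-{(2R)-4-[4-(benzyloxy)-3-methoxyphenyl]-1-[2-(2-phenylethyl)-1,3-dioxolan-2-yl]butan-2-yl}phenol; 13 benzyloxyacetyl chloride
Product: 15 2-(benzyloxy)-1-{4,6-bis(benzyloxy)-2-hydroxy-3-[(2R)-4-[4-(benzyloxy)-3-methoxyphenyl]-1-[2-(2-phenylethyl)-1,3-dioxolan-2-yl]butan-2-yl]phenyl}ethanone, via bromomagnesium phenolate 14 (not isolated)
Conditions: EtMgBr (1.0 equiv), Et2O, 0 °C; solvent change to toluene; 13 (1.1 equiv), 0 °C → rt; aq. NH4Cl
Reagents that add atoms: none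
Why: Magnesium phenolate-templated ortho-acylation (the acyl counterpart of the magnesium-mediated ortho-formylation of phenols), in which the acyl chloride bound to magnesium in a non-coordinating solvent is delivered through a six-membered transition state to the only free ortho carbon, so the ketone should land between the phenol and a benzyloxy group as the future C4a requires; the medium stays non-protic, so the dioxolane and benzyl ethers survive.

Step 9
Reactants: 15 2-(benzyloxy)-1-{4,6-bis(benzyloxy)-2-hydroxy-3-[(2R)-4-[4-(benzyloxy)-3-methoxyphenyl]-1-[2-(2-phenylethyl)-1,3-dioxolan-2-yl]butan-2-yl]phenyl}ethanone; 16 benzoyl chloride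
Product: 17 2-[(benzyloxy)acetyl]-3,5-bis(benzyloxy)-6-{(2R)-4-[4-(benzyloxy)-3-methoxyphenyl]-1-[2-(2-phenylethyl)-1,3-dioxolan-2-yl]butan-2-yl}phenyl benzoate
Conditions: Et3N, DMAP (cat.), CH2Cl2, 0 °C → rt
Reagents that add atoms: none
Why: DMAP-catalysed esterification of the chelated phenol should give the benzoate needed for the acyl shift.

Step 10
Reactants: 17 2-[(benzyloxy)acetyl]-3,5-bis(benzyloxy)-6-{(2R)-4-[4-(benzyloxy)-3-methoxyphenyl]-1-[2-(2-phenylethyl)-1,3-dioxolan-2-yl]butan-2-yl}phenyl benzoate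
Product: 18 2-(benzyloxy)-1-{4,6-bis(benzyloxy)-2-hydroxy-3-[(2R)-4-[4-(benzyloxy)-3-methoxyphenyl]-1-[2-(2-phenylethyl)-1,3-dioxolan-2-yl]butan-2-yl]phenyl}-3-phenylpropane-1,3-dione (central carbon not defined; keto and enol forms)
Conditions: LiN(SiMe3)2 (2.5 equiv), THF, −78 → 0 °C; aq. NH4Cl
Reagents that add atoms: none
Why: Baker–Venkataraman rearrangement, in which the enolate of the α-benzyloxy ketone attacks the neighbouring benzoate through a six-membered transition state and releases the phenoxide; the dioxolane keeps the side-chain ketone from forming an enolate that would compete for the benzoyl group.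

Step 11
Reactants: 18 2-(benzyloxy)-1-{4,6-bis(benzyloxy)-2-hydroxy-3-[(2R)-4-[4-(benzyloxy)-3-methoxyphenyl]-1-[2-(2-phenylethyl)-1,3-dioxolan-2-yl]butan-2-yl]phenyl}-3-phenylpropane-1,3-dione
Product: 20 3,5,7-tris(benzyloxy)-8-{(3R)-1-[4-(benzyloxy)-3-methoxyphenyl]-5-oxo-7-phenylheptan-3-yl}-2-phenyl-4H-chromen-4-one, via side-chain ketone 19 (not isolated)
Conditions: conc. HCl (cat.), AcOH/H2O 9:1, 60 °C
Reagents that add atoms: water O
Why: Aqueous acid hydrolyses the dioxolane and cyclodehydrates the 2-hydroxyaryl 1,3-diketone (6-exo-trig attack of the phenol on the benzoyl carbonyl, then loss of water) to close flavone ring C, and the order of the two events does not matter.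

Step 12
Reactants: 20 3,5,7-tris(benzyloxy)-8-{(3R)-1-[4-(benzyloxy)-3-methoxyphenyl]-5-oxo-7-phenylheptan-3-yl}-2-phenyl-4H-chromen-4-one
Product: 21 3,5,7-trihydroxy-8-[(3R)-1-(4-hydroxy-3-methoxyphenyl)-5-oxo-7-phenylheptan-3-yl]-2-phenyl-4H-chromen-4-one (CNP0164153.1)
Conditions: H2 (1 atm), 10% Pd/C, EtOAc/MeOH, rt
Reagents that add atoms: none
Why: Hydrogenolysis of the four benzyl ethers over Pd/C should leave the dialkyl ketone, the methyl ether, the flavonol C2–C3 double bond and the (R)-methine untouched.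

**Compound list**

1 | 2,4,6-trihydroxybenzaldehyde | O=Cc1c(O)cc(O)cc1O | starting material
2 | 4,6-bis(benzyloxy)-2-hydroxybenzaldehyde | O=Cc1c(O)cc(OCc2ccccc2)cc1OCc1ccccc1 | intermediate
3 | 2-(4-hydroxy-3-methoxyphenyl)ethanol | COc1cc(CCO)ccc1O | starting material
4 | 2-[4-(benzyloxy)-3-methoxyphenyl]ethanol | COc1cc(CCO)ccc1OCc1ccccc1 | intermediate
5 | 1-(benzyloxy)-4-(2-bromoethyl)-2-methoxybenzene | COc1cc(CCBr)ccc1OCc1ccccc1 | intermediate
6 | {2-[4-(benzyloxy)-3-methoxyphenyl]ethyl}magnesium bromide (not isolated) | COc1cc(CC[Mg]Br)ccc1OCc1ccccc1 | intermediate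
7 | racemic 3,5-bis(benzyloxy)-2-{3-[4-(benzyloxy)-3-methoxyphenyl]-1-hydroxypropyl}phenol | COc1cc(CCC(O)c2c(O)cc(OCc3ccccc3)cc2OCc2ccccc2)ccc1OCc1ccccc1 | intermediate
8 | methyl 3-phenylpropanoate | COC(=O)CCc1ccccc1 | starting material
9 | 2-methoxy-4-phenylbut-1-ene | COC(=C)CCc1ccccc1 | intermediate
10 | 3,5-bis(benzyloxy)-6-{3-[4-(benzyloxy)-3-methoxyphenyl]propylidene}cyclohexa-2,4-dien-1-one (ortho-quinone methide, alkene geometry not defined, not isolated) | COc1cc(CCC=C2C(=O)C=C(OCc3ccccc3)C=C2OCc2ccccc2)ccc1OCc1ccccc1 | intermediate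
11 | (4R)-5,7-bis(benzyloxy)-4-{2-[4-(benzyloxy)-3-methoxyphenyl]ethyl}-2-methoxy-2-(2-phenylethyl)chroman, both C2 epimers | COC1(CCc2ccccc2)C[C@@H](CCc2ccc(OCc3ccccc3)c(OC)c2)c2c(OCc3ccccc3)cc(OCc3ccccc3)cc2O1 | intermediate
12 | 3,5-bis(benzyloxy)-2-{(2R)-4-[4-(benzyloxy)-3-methoxyphenyl]-1-[2-(2-phenylethyl)-1,3-dioxolan-2-yl]butan-2-yl}phenol | COc1cc(CC[C@H](CC2(CCc3ccccc3)OCCO2)c2c(O)cc(OCc3ccccc3)cc2OCc2ccccc2)ccc1OCc1ccccc1 | intermediate
13 | benzyloxyacetyl chloride | O=C(Cl)COCc1ccccc1 | starting material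
14 | bromomagnesium phenolate of 12 (not isolated) | COc1cc(CC[C@H](CC2(CCc3ccccc3)OCCO2)c2c(O[Mg]Br)cc(OCc3ccccc3)cc2OCc2ccccc2)ccc1OCc1ccccc1 | intermediate
15 | 2-(benzyloxy)-1-{4,6-bis(benzyloxy)-2-hydroxy-3-[(2R)-4-[4-(benzyloxy)-3-methoxyphenyl]-1-[2-(2-phenylethyl)-1,3-dioxolan-2-yl]butan-2-yl]phenyl}ethanone | COc1cc(CC[C@H](CC2(CCc3ccccc3)OCCO2)c2c(O)c(C(=O)COCc3ccccc3)c(OCc3ccccc3)cc2OCc2ccccc2)ccc1OCc1ccccc1 | intermediate
16 | benzoyl chloride | O=C(Cl)c1ccccc1 | starting material
17 | 2-[(benzyloxy)acetyl]-3,5-bis(benzyloxy)-6-{(2R)-4-[4-(benzyloxy)-3-methoxyphenyl]-1-[2-(2-phenylethyl)-1,3-dioxolan-2-yl]butan-2-yl}phenyl benzoate | COc1cc(CC[C@H](CC2(CCc3ccccc3)OCCO2)c2c(OC(=O)c3ccccc3)c(C(=O)COCc3ccccc3)c(OCc3ccccc3)cc2OCc2ccccc2)ccc1OCc1ccccc1 | intermediate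
18 | 2-(benzyloxy)-1-{4,6-bis(benzyloxy)-2-hydroxy-3-[(2R)-4-[4-(benzyloxy)-3-methoxyphenyl]-1-[2-(2-phenylethyl)-1,3-dioxolan-2-yl]butan-2-yl]phenyl}-3-phenylpropane-1,3-dione (central carbon not defined) | COc1cc(CC[C@H](CC2(CCc3ccccc3)OCCO2)c2c(O)c(C(=O)C(OCc3ccccc3)C(=O)c3ccccc3)c(OCc3ccccc3)cc2OCc2ccccc2)ccc1OCc1ccccc1 | intermediate
19 | 2-(benzyloxy)-1-{4,6-bis(benzyloxy)-3-[(3R)-1-[4-(benzyloxy)-3-methoxyphenyl]-5-oxo-7-phenylheptan-3-yl]-2-hydroxyphenyl}-3-phenylpropane-1,3-dione (central carbon not defined, not isolated) | COc1cc(CC[C@H](CC(=O)CCc2ccccc2)c2c(O)c(C(=O)C(OCc3ccccc3)C(=O)c3ccccc3)c(OCc3ccccc3)cc2OCc2ccccc2)ccc1OCc1ccccc1 | intermediate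
20 | 3,5,7-tris(benzyloxy)-8-{(3R)-1-[4-(benzyloxy)-3-methoxyphenyl]-5-oxo-7-phenylheptan-3-yl}-2-phenyl-4H-chromen-4-one | COc1cc(CC[C@H](CC(=O)CCc2ccccc2)c2c(OCc3ccccc3)cc(OCc3ccccc3)c3c(=O)c(OCc4ccccc4)c(-c4ccccc4)oc23)ccc1OCc1ccccc1 | intermediate
21 | 3,5,7-trihydroxy-8-[(3R)-1-(4-hydroxy-3-methoxyphenyl)-5-oxo-7-phenylheptan-3-yl]-2-phenyl-4H-chromen-4-one | COc1cc(CC[C@H](CC(=O)CCc2ccccc2)c2c(O)cc(O)c3c(=O)c(O)c(-c4ccccc4)oc23)ccc1O | target

**Step count**

Total: 12 steps. Longest linear sequence: 10 steps (steps 2, 3, 4, 6, 7, 8, 9, 10, 11, 12, from compound 3).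

**Steps most likely to fail**

Step 6. The methide here carries a flexible alkyl chain, not an aryl group, so facial discrimination by the phosphate may be weak. Uncatalysed addition, tautomerisation of the methide to the 2-vinylphenol and hydrolysis of the enol ether may also take material away. The fallback replaces catalyst control by auxiliary control, using the known diastereoselective [4+2] of ortho-quinone methides generated without acid at low temperature with enol ethers of trans-2-phenylcyclohexanol; it sets out from 2 and comes back at 12. Aldehyde 2 would be converted with Boc2O, i-Pr2NEt and DMAP (cat.) into 3,5-bis(benzyloxy)-2-formylphenyl tert-butyl carbonate F1. The trans-2-phenylcyclohexanol enantiomer that delivers the (4R) adduct would be acylated with 3-phenylpropanoyl chloride (pyridine, DMAP) to trans-2-phenylcyclohexyl 3-phenylpropanoate F2, and methylenation with Cp2TiMe2 would give the chiral enol ether trans-1-[(4-phenylbut-1-en-2-yl)oxy]-2-phenylcyclohexane F3. Grignard reagent 6 (1.1 equiv) would be added to F1 at −78 °C in the presence of F3 and the mixture warmed. The magnesium alkoxide takes over the Boc group, tert-butyl carbonate leaves, and methide 10 is trapped in an endo cycloaddition in which the phenyl group of the auxiliary blocks one face of the enol ether. The product would be (4R)-5,7-bis(benzyloxy)-4-{2-[4-(benzyloxy)-3-methoxyphenyl]ethyl}-2-(2-phenylethyl)-2-[(trans-2-phenylcyclohexyl)oxy]chroman F4. Transketalisation of F4 under the conditions of step 7 would give 12 and return the auxiliary.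

Step 8. The phenolate may be acylated on oxygen, not carbon, and the Lewis-basic ketal and ether oxygens may weaken the magnesium template so that ortho delivery is lost. The fallback builds the ketone in three steps around the magnesium-mediated ortho-formylation (Casnati–Skattebøl), whose regiochemistry is secure; it sets out from 12 and comes back at 15. Phenol 12 would be formylated with MgCl2, Et3N and paraformaldehyde in MeCN at reflux to 4,6-bis(benzyloxy)-2-hydroxy-3-{(2R)-4-[4-(benzyloxy)-3-methoxyphenyl]-1-[2-(2-phenylethyl)-1,3-dioxolan-2-yl]butan-2-yl}benzaldehyde F5. (Benzyloxymethyl)lithium (2.2 equiv, from Bu3SnCH2OBn and n-BuLi, THF, −78 °C) would add to the aldehyde to give 2-[2-(benzyloxy)-1-hydroxyethyl]-3,5-bis(benzyloxy)-6-{(2R)-4-[4-(benzyloxy)-3-methoxyphenyl]-1-[2-(2-phenylethyl)-1,3-dioxolan-2-yl]butan-2-yl}phenol F6 (carbinol centre not defined). Oxidation of the benzylic alcohol with MnO2 in CH2Cl2 would give 15.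

Step 7. The liberated phenol may re-close on the oxocarbenium ion (ring–chain isomerisation to a hydroxyethyl chroman ketal), or the ketal may lose methanol to a 4H-chromene, so that the open dioxolane is not obtained cleanly. The fallback masks the phenol while the dioxolane is made and frees it with base, which cannot catalyse ketal exchange; it sets out from 11 and comes back at 12. Ketal 11 would be hydrolysed (AcOH/THF/H2O, rt) to (5R)-5-[2,4-bis(benzyloxy)-6-hydroxyphenyl]-7-[4-(benzyloxy)-3-methoxyphenyl]-1-phenylheptan-3-one F7, which may rest as its cyclic hemiketal. Acetylation (Ac2O, pyridine, DMAP) would drain it to the aryl acetate 3,5-bis(benzyloxy)-2-{(3R)-1-[4-(benzyloxy)-3-methoxyphenyl]-5-oxo-7-phenylheptan-3-yl}phenyl acetate F8. Ketalisation (ethylene glycol, PPTS, benzene, Dean–Stark) would give 3,5-bis(benzyloxy)-2-{(2R)-4-[4-(benzyloxy)-3-methoxyphenyl]-1-[2-(2-phenylethyl)-1,3-dioxolan-2-yl]butan-2-yl}phenyl acetate F9, and K2CO3 in MeOH would release 12.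

Further compounds
F1 | step 6 | 3,5-bis(benzyloxy)-2-formylphenyl tert-butyl carbonate | CC(C)(C)OC(=O)Oc1cc(OCc2ccccc2)cc(OCc2ccccc2)c1C=O
F2 | step 6 | trans-2-phenylcyclohexyl 3-phenylpropanoate (one enantiomer; the SMILES of F2–F4 omit the stereocentres of the auxiliary) | O=C(CCc1ccccc1)OC1CCCCC1c1ccccc1
F3 | step 6 | trans-1-[(4-phenylbut-1-en-2-yl)oxy]-2-phenylcyclohexane | C=C(CCc1ccccc1)OC1CCCCC1c1ccccc1
F4 | step 6 | (4R)-5,7-bis(benzyloxy)-4-{2-[4-(benzyloxy)-3-methoxyphenyl]ethyl}-2-(2-phenylethyl)-2-[(trans-2-phenylcyclohexyl)oxy]chroman (C2 not defined) | COc1cc(CC[C@@H]2CC(CCc3ccccc3)(OC3CCCCC3c3ccccc3)Oc3cc(OCc4ccccc4)cc(OCc4ccccc4)c32)ccc1OCc1ccccc1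
F5 | step 8 | 4,6-bis(benzyloxy)-2-hydroxy-3-{(2R)-4-[4-(benzyloxy)-3-methoxyphenyl]-1-[2-(2-phenylethyl)-1,3-dioxolan-2-yl]butan-2-yl}benzaldehyde | COc1cc(CC[C@H](CC2(CCc3ccccc3)OCCO2)c2c(O)c(C=O)c(OCc3ccccc3)cc2OCc2ccccc2)ccc1OCc1ccccc1
F6 | step 8 | 2-[2-(benzyloxy)-1-hydroxyethyl]-3,5-bis(benzyloxy)-6-{(2R)-4-[4-(benzyloxy)-3-methoxyphenyl]-1-[2-(2-phenylethyl)-1,3-dioxolan-2-yl]butan-2-yl}phenol (carbinol centre not defined) | COc1cc(CC[C@H](CC2(CCc3ccccc3)OCCO2)c2c(O)c(C(O)COCc3ccccc3)c(OCc3ccccc3)cc2OCc2ccccc2)ccc1OCc1ccccc1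
F7 | step 7 | (5R)-5-[2,4-bis(benzyloxy)-6-hydroxyphenyl]-7-[4-(benzyloxy)-3-methoxyphenyl]-1-phenylheptan-3-one | COc1cc(CC[C@H](CC(=O)CCc2ccccc2)c2c(O)cc(OCc3ccccc3)cc2OCc2ccccc2)ccc1OCc1ccccc1
F8 | step 7 | 3,5-bis(benzyloxy)-2-{(3R)-1-[4-(benzyloxy)-3-methoxyphenyl]-5-oxo-7-phenylheptan-3-yl}phenyl acetate | COc1cc(CC[C@H](CC(=O)CCc2ccccc2)c2c(OC(C)=O)cc(OCc3ccccc3)cc2OCc2ccccc2)ccc1OCc1ccccc1
F9 | step 7 | 3,5-bis(benzyloxy)-2-{(2R)-4-[4-(benzyloxy)-3-methoxyphenyl]-1-[2-(2-phenylethyl)-1,3-dioxolan-2-yl]butan-2-yl}phenyl acetate | COc1cc(CC[C@H](CC2(CCc3ccccc3)OCCO2)c2c(OC(C)=O)cc(OCc3ccccc3)cc2OCc2ccccc2)ccc1OCc1ccccc1
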